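**Assumption:** the SMILES shows one enol tautomer of 2-benzoyl-4-methyl-6,6-diprenylcyclohexane-1,3,5-trione. The enol forms interconvert freely and the molecule has no stereocentre, so the route aims at this tautomeric system and needs no stereocontrol.

## Structural features

The target (C24H28O4) is a dearomatised acylphloroglucinol: a single carbocycle, an enolised cyclohexane-1,3,5-trione drawn as a cyclohexa-2,5-dienone, in which every ring carbon is substituted. With atom labels taken from the SMILES, C1 is the sp3 carbon bearing two prenyl (3-methylbut-2-en-1-yl) chains, C2 and C6 are the oxygenated carbons on either side of it, C3 carries the methyl group, C4 is the ring ketone and C5 carries the exocyclic benzoyl group. There is no stereocentre, because C1 bears two identical chains and C3 and C5 are trigonal in every enol form. The fragile groups are the two trisubstituted alkenes, which can cyclise onto the enol oxygens at C2 and C6 under strong acid, and the non-enolisable 1,3-dicarbonyl unit C2–C1–C6, which is open to retro-Claisen cleavage by nucleophiles whenever the rest of the ring is not held as an enolate. The real difficulty is C1, a fully substituted carbon between two carbonyl-level carbons that must stand in a fixed relation to the methyl group at C3 and the benzoyl group at C5. In any aromatic precursor C1 and C3 are both nucleophilic and three oxygens compete, so the problem is one of regiocontrol, not stereocontrol. The key step exploits the fact that the ring is the sum of two three-carbon units of opposite polarity: C6–C1–C2 is a masked, symmetric dialkylmalonyl unit that already contains the quaternary carbon, and C3–C4–C5 with its benzoyl group is a masked 1-phenylpentane-1,3-dione whose two carbanionic sites, C3 and C5, stand 1,3 to each other. Joining the two units at C2–C3 and C5–C6 closes the carbocycle on both sides of C1 without any alkylation of a ring.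

## Logic of the disconnections

In one sentence: the carbocycle of 10 is made in one flask by a [3+3] double C-acylation in which dianion 8 is acylated first at its terminal carbon and then at its central carbon by the two ester groups of 4.

**10 to 9.** The ring bond C5–C6 is cut. C5, C4, C6 and the benzoyl carbonyl form a β-triketone, the retron of an intramolecular Claisen (Dieckmann) acylation, so the cut turns C6 into an ester carbonyl that is still attached to C1. The gain is the loss of the only ring: 9 is a linear 3,5,7-triketo ester. The forward step must close through carbon C5 and not through the enol oxygen on C4, and it must tolerate a fully substituted carbon next to the electrophilic ester.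

**9 to 8 and 4.** The bond C2–C3 is cut. C3 is the γ-carbon of a β-diketone and is available as the terminal carbanion of 8, and C2 is the second ester carbonyl on the same quaternary carbon. Both cuts therefore fall on either side of C1 and divide the skeleton into an eleven-carbon and a thirteen-carbon half. The gain is that C1, the hardest atom, is confined to the symmetric compound 4, whose two electrophilic carbons are identical, so it does not matter which reacts first, and both bonds can be made in the same flask. The forward step demands attack by the terminal carbon of 8 first, a ring closure that is faster than a second intermolecular acylation, and one equivalent of base beyond the two that make 8. Dianion 8 comes from 7 by twofold deprotonation; the phenyl side of 7 has no α-hydrogen, so only one dianion can form.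

**4 to 3, then to 1 and 2.** The two bonds from C1 to the prenyl CH2 groups are cut. C1 is the α-carbon of a malonate, the only acidic carbon of 1, so both chains come from 2 by enolate alkylation. The gain is two commodity compounds. The forward step demands substitution at the primary carbon of 2 (not allylic transposition) and a complete second alkylation through 3.

**7 to 5 and 6.** The bond C4–C5 is cut, the Claisen retron of a β-diketone. The gain is again two commodity compounds. The forward step demands cross-condensation in preference to self-condensation of either partner.

## Other disconnections considered

**Alternative 1:** the first route that comes to mind cuts both bonds from C1 to the prenyl groups on an aromatic precursor, (2,4,6-trihydroxy-3-methylphenyl)(phenyl)methanone A1. The forward key step is a base-mediated dearomative double C-prenylation of A1 with 2, passing through the monoprenyl phenol A2. In A2 the ring carbons C1 (already prenylated) and C3 (methylated) are both nucleophilic positions of the same phloroglucinolate. The second alkylation must choose the more hindered C1; attack at C3 would give a constitutional isomer with a methyl/prenyl quaternary carbon and the same mass. Three phenoxide oxygens compete as well, and A1 itself costs an acylation step. The chosen plan makes C1 quaternary on a malonate, where no other carbon and no oxygen can compete, and never alkylates a ring.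

**Alternative 2:** the exocyclic bond from C5 to the benzoyl carbonyl is cut. The forward key step is O-benzoylation of the enolised trione A3 (3,5-dihydroxy-2-methyl-4,4-diprenylcyclohexa-2,5-dien-1-one) to the enol benzoate A4, followed by a cyanide-catalysed 1,3-shift of the acyl group from oxygen to C5. This only postpones the problem, because A3 still has to be built with its quaternary carbon. If A3 were made by the same kind of annulation, the three-carbon nucleophile would be an unactivated ethyl ketone with no bias for the second enolisation. In 7 the benzoyl group acidifies C5 and leaves C3 as the only site for the second deprotonation, so it is an asset and not a burden. Carrying it from the start saves two steps and avoids acyl transfer among three enol oxygens and two ring carbons.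

**Alternative 3:** the bonds C5–C6 and C3–C4 are cut so that C4–C5 is excised as an alkyne, with strain release as the driving force. The forward key step is the thermal opening of the cyclobutenone A5 (3-ethoxy-2-methyl-4,4-diprenylcyclobut-2-en-1-one) to a vinylketene, its [2+2] cycloaddition with an alkoxyalkyne, a second 4π opening and a 6π electrocyclisation to the 6,6-diprenylcyclohexa-2,4-dienone A6. A5 itself requires a dialkylketene and an ynol ether cycloaddition. Each ketene intermediate of the cascade carries two prenyl alkenes three atoms away, well placed for an intramolecular ketene–alkene [2+2] trap. The benzoyl group cannot be carried through, since an acyl-substituted ynol ether is a poor ketenophile, so A6 would still need ether cleavage and the acylation of Alternative 2. That is at least seven steps against three.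

Key step: step 3

## Route

**Step 1**
Reactants: 1 dimethyl malonate; 2 1-bromo-3-methylbut-2-ene (prenyl bromide)
Product: 4 dimethyl 2,2-bis(3-methylbut-2-en-1-yl)propanedioate, via monoprenyl malonate 3 (not isolated)
Conditions: NaH (2.3 equiv), THF, 0 °C; 2 (2.3 equiv), 0 °C to 50 °C
Reagents that add atoms: none
Why: Twofold SN2 alkylation of a malonate enolate (malonic ester synthesis): the soft, stabilised carbanion attacks the unhindered primary carbon of the allylic bromide, so the linear prenyl chain and not the 1,1-dimethylallyl isomer is attached, and the second alkylation makes C1 quaternary at the only acidic carbon of the molecule, where neither an oxygen nor another carbon can compete.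

**Step 2**
Reactants: 5 acetophenone; 6 ethyl propanoate
Product: 7 1-phenylpentane-1,3-dione
Conditions: NaH (2.2 equiv), 6 (2.0 equiv), THF, reflux; then cold 1 M HCl
Reagents that add atoms: none
Why: Crossed Claisen condensation of a methyl ketone with an ester: 5 has a single enolisable position and is the more acidic partner, so its enolate is acylated by 6, and the irreversible deprotonation of the β-diketone by NaH (loss of H2) pulls the equilibrium to the sodium salt of 7, which acid releases; this step forms the ring bond C4–C5.

**Step 3**
Reactants: 7 1-phenylpentane-1,3-dione; 4 dimethyl 2,2-bis(3-methylbut-2-en-1-yl)propanedioate
Product: 10 2-benzoyl-3,5-dihydroxy-6-methyl-4,4-bis(3-methylbut-2-en-1-yl)cyclohexa-2,5-dien-1-one (the target), via dilithium dienediolate 8 (not isolated), via triketo ester 9 (not isolated)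
Conditions: 7, LiN(iPr)2 (3.3 equiv), THF, −78 to 0 °C; 4 (1.0 equiv), −78 °C to rt, then 45 °C; cold 1 M HCl to pH 3
Reagents that add atoms: none
Why: Two equivalents of LiN(iPr)2 convert 7 into dienediolate 8, whose terminal carbon (the future C3) is its most basic and most nucleophilic site and adds to one of the two equivalent ester carbonyls of 4 (the future C2), methoxide being expelled to give 9. The third equivalent of base removes the newly acidified C3–H of 9, and the carbon between the benzoyl group and the C4 carbonyl (the future C5) then attacks the remaining ester (the future C6) in an intramolecular Claisen (Dieckmann) condensation, after which loss of the second methoxide and deprotonation leave the dienolate of 10, released by cold dilute acid. The closest known reaction types are the γ-acylation of β-diketone dianions by esters, the Claisen cyclisation of 3,5,7-triketo esters to acylphloroglucinols and, for the overall [3+3] pattern, the condensation of dialkylmalonic esters with urea to barbiturates, of which this is the all-carbon counterpart. The one ring is closed by a 6-exo-trig attack of a β-diketonate carbon on an ester carbonyl (enolendo or enolexo, both allowed for six-membered rings), helped by the gem-dialkyl effect of the two prenyl groups on C1. No stereocentre is formed, since C1 carries two identical chains and C3 and C5 end up trigonal. Three selectivities are needed and each is secured by the substrates: the site of the first attack (the phenyl side of 7 has no α-hydrogen, so only one dianion and one terminal carbanion exist, and the symmetry of 4 makes the choice of ester irrelevant), carbon against oxygen in the closure (acylation at the enol oxygen on C4 is reversible in the presence of methoxide whereas C-acylation ends in the strongly stabilised enolate of a β-triketone, and because C1 has no hydrogen no aldol route to a resorcinol exists), and one molecule of 8 per molecule of 4 (the remaining ester of 9 is hindered and sits in a dianion, so the intramolecular closure should outrun a second intermolecular acylation). The prenyl alkenes are inert to the amide base and meet acid only briefly and cold.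

## Compound list

1 | dimethyl malonate | COC(=O)CC(=O)OC | starting material
2 | 1-bromo-3-methylbut-2-ene (prenyl bromide) | CC(C)=CCBr | starting material
3 | dimethyl 2-(3-methylbut-2-en-1-yl)propanedioate (not isolated) | COC(=O)C(CC=C(C)C)C(=O)OC | intermediate
4 | dimethyl 2,2-bis(3-methylbut-2-en-1-yl)propanedioate | COC(=O)C(CC=C(C)C)(CC=C(C)C)C(=O)OC | intermediate
5 | acetophenone | CC(=O)c1ccccc1 | starting material
6 | ethyl propanoate | CCC(=O)OCC | starting material
7 | 1-phenylpentane-1,3-dione | CCC(=O)CC(=O)c1ccccc1 | intermediate
8 | dilithium 1-phenylpenta-1,3-diene-1,3-bis(olate) (not isolated; double-bond geometry undefined and without consequence, both carbons stay trigonal in 10) | [Li+].[Li+].CC=C([O-])C=C([O-])c1ccccc1 | intermediate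
9 | methyl 4-methyl-2,2-bis(3-methylbut-2-en-1-yl)-3,5,7-trioxo-7-phenylheptanoate (not isolated; drawn as the neutral triketo form, C4 of the chain is enolised in the flask and has no fixed configuration) | COC(=O)C(CC=C(C)C)(CC=C(C)C)C(=O)C(C)C(=O)CC(=O)c1ccccc1 | intermediate
10 | 2-benzoyl-3,5-dihydroxy-6-methyl-4,4-bis(3-methylbut-2-en-1-yl)cyclohexa-2,5-dien-1-one (no stereocentre) | CC(C)=CCC1(CC=C(C)C)C(O)=C(C)C(=O)C(C(=O)c2ccccc2)=C1O | target

## Step count and risk

Total step count: 3 (steps 1 and 2 are independent; step 3 joins their products).
Longest linear sequence: 2 steps (step 1 or step 2, then step 3).

**Step 3 (key step).** The most likely failure is a slow first acylation, because a secondary carbanion terminus meets an ester on a quaternary carbon; proton transfer and a second intermolecular acylation of the remaining ester could then compete with ring closure. The second risk is closure through the enol oxygen on C4 in place of carbon C5.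

The fallback separates the two acylations and gives the two electrophilic carbons different reactivity. It sets out from 4, which is mono-saponified (KOH, 1 equiv, MeOH, rt; the carboxylate formed protects the second ester) to the half ester 2-(methoxycarbonyl)-5-methyl-2-(3-methylbut-2-en-1-yl)hex-4-enoic acid F1. F1 is activated under neutral conditions with 1,1'-carbonyldiimidazole in THF to the N-acylimidazole methyl 2-(1H-imidazole-1-carbonyl)-5-methyl-2-(3-methylbut-2-en-1-yl)hex-4-enoate F2. Addition of F2 to 8 (made from 7 as in step 3) at −78 °C should acylate only the terminal carbon and, after mild acidic work-up, return to the route at 9, now isolated. Compound 9 is then closed in a separate operation under equilibrating conditions (Mg(OMe)2, MeOH, rt to reflux), where magnesium chelation of the β-triketone favours C-acylation and any O-acylated material is reopened by methoxide, to give 10.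

**Step 1.** The most likely failure is an incomplete second alkylation, so that mono- and dialkylated malonates of similar polarity have to be separated, together with a small amount of allylic transposition. The fallback changes the carbon acid. It sets out from 2, which alkylates Meldrum's acid twice (K2CO3, DMF, rt; the far more acidic and sterically compact cyclic malonate is dialkylated readily) to 2,2-dimethyl-5,5-bis(3-methylbut-2-en-1-yl)-1,3-dioxane-4,6-dione F3. NaOMe in MeOH opens F3 with loss of acetone to the sodium salt of the half ester F1, and MeI added to the same flask esterifies the carboxylate, returning to the route at 4.

**Step 2.** The most likely failure is self-condensation of 6 and aldol self-condensation of 5 under the equilibrating conditions, which would consume both partners. The fallback replaces the acylation by an aldol addition and an oxidation. It sets out from 5, whose lithium enolate (LiN(iPr)2, THF, −78 °C) adds to propanal to give racemic 3-hydroxy-1-phenylpentan-1-one F4. Oxidation of F4 with Dess–Martin periodinane in CH2Cl2 returns to the route at 7.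

## Further compounds

F1 | step 3 | 2-(methoxycarbonyl)-5-methyl-2-(3-methylbut-2-en-1-yl)hex-4-enoic acid | COC(=O)C(CC=C(C)C)(CC=C(C)C)C(=O)O
F2 | step 3 | methyl 2-(1H-imidazole-1-carbonyl)-5-methyl-2-(3-methylbut-2-en-1-yl)hex-4-enoate | COC(=O)C(CC=C(C)C)(CC=C(C)C)C(=O)n1ccnc1
F3 | step 1 | 2,2-dimethyl-5,5-bis(3-methylbut-2-en-1-yl)-1,3-dioxane-4,6-dione | CC(C)=CCC1(CC=C(C)C)C(=O)OC(C)(C)OC1=O
F4 | step 2 | 3-hydroxy-1-phenylpentan-1-one (racemic) | CCC(O)CC(=O)c1ccccc1
A1 | alternative 1 | (2,4,6-trihydroxy-3-methylphenyl)(phenyl)methanone | Cc1c(O)cc(O)c(C(=O)c2ccccc2)c1O
A2 | alternative 1 | [2,4,6-trihydroxy-3-methyl-5-(3-methylbut-2-en-1-yl)phenyl](phenyl)methanone | Cc1c(O)c(CC=C(C)C)c(O)c(C(=O)c2ccccc2)c1O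
A3 | alternative 2 | 3,5-dihydroxy-2-methyl-4,4-bis(3-methylbut-2-en-1-yl)cyclohexa-2,5-dien-1-one | CC(C)=CCC1(CC=C(C)C)C(O)=C(C)C(=O)C=C1O
A4 | alternative 2 | 5-hydroxy-4-methyl-3-oxo-6,6-bis(3-methylbut-2-en-1-yl)cyclohexa-1,4-dien-1-yl benzoate | CC(C)=CCC1(CC=C(C)C)C(O)=C(C)C(=O)C=C1OC(=O)c2ccccc2
A5 | alternative 3 | 3-ethoxy-2-methyl-4,4-bis(3-methylbut-2-en-1-yl)cyclobut-2-en-1-one | CCOC1=C(C)C(=O)C1(CC=C(C)C)CC=C(C)C
A6 | alternative 3 | 3,5-diethoxy-4-methyl-6,6-bis(3-methylbut-2-en-1-yl)cyclohexa-2,4-dien-1-one | CCOC1=CC(=O)C(CC=C(C)C)(CC=C(C)C)C(OCC)=C1C
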